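**Plan**
1. The target is a single 25-membered ring made of the ester carbon C1, the methylenes C2–C24 and one ring oxygen. It has no stereocentre.
2. Enabling feature: C16 and C17 (counted from the carbonyl carbon C1) are two neighbouring, unsubstituted ring CH2 groups far from the ester. Their bond can be traced back to a C16=C17 alkene, and that to a C16–SO2–C17 bridge in a 26-membered ring.
3. Retrosynthetic cuts, in order: C16–C17 (one sulfur atom inserted), then S–C17, then the acyl bond C1–O.
4. Forward: the C1–C16 thiol acid and the C17–C24 bromo alcohol are joined as an ester, and thiolate alkylation closes the 26-membered thialactone. Sulfur is then oxidised to the sulfone, loss of SO2 contracts the ring to 25 members, and hydrogenation saturates C16=C17.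
5. Stereochemistry: nothing has to be set, because the alkene geometry and the short-lived centres of the contraction vanish in the last step.

Key step: step 4

Assumption: the unsaturated lactone from the key step is drawn as its E isomer, the geometry expected to prevail for a dialkyl sulfone under strongly basic conditions, and any Z isomer is simply carried into the hydrogenation; ring locants in the systematic names start at the ring oxygen, so chain atoms C16 and C17 are ring atoms 17 and 19 in the sulfur-containing rings and 17 and 18 in the unsaturated lactone.

**Step 1**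
Reactants: 1 16-sulfanylhexadecanoic acid; 2 8-bromooctan-1-ol
Product: 3 8-bromooctyl 16-sulfanylhexadecanoate
Conditions: TsOH·H2O (5 mol %), toluene, reflux, Dean–Stark trap, Ar
Reagents that add atoms: none
Why: Fischer esterification driven by azeotropic removal of water: under acid catalysis the primary alcohol is acylated in preference to the thiol and any thioester that forms is transesterified to the more stable oxygen ester, as in the technical preparation of mercaptoalkanoate esters, while the un-ionised thiol leaves the primary bromide alone.

**Step 2**
Reactants: 3 8-bromooctyl 16-sulfanylhexadecanoate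
Product: 5 1-oxa-18-thiacyclohexacosan-2-one, via caesium thiolate 4 (not isolated)
Conditions: Cs2CO3 (2.5 equiv), degassed DMF, 55 °C, Ar; 3 in DMF added by syringe pump over 16 h (final 2 mM)
Reagents that add atoms: none
Why: Intramolecular SN2 thioetherification (exo-tet closure of the 26-membered ring) under pseudo-high dilution: the soft, loosely ion-paired caesium thiolate attacks the primary bromide faster than it meets a second molecule at the low stationary concentration, a large unstrained ring carries little closure penalty, and dry Cs2CO3 in DMF leaves the ester untouched.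

**Step 3**
Reactants: 5 1-oxa-18-thiacyclohexacosan-2-one
Product: 7 1-oxa-18-thiacyclohexacosan-2-one 18,18-dioxide, via sulfoxide 6 (not isolated)
Conditions: mCPBA (2.3 equiv), CH2Cl2, 0 °C to rt
Reagents that add atoms: mCPBA (3-chloroperoxybenzoic acid), OOC(=O)c1cccc(Cl)c1
Why: Sulfide-to-sulfone oxidation by two successive electrophilic oxygen transfers from the peracid, to which the saturated chains and the lactone are inert.

**Step 4**
Reactants: 7 1-oxa-18-thiacyclohexacosan-2-one 18,18-dioxide
Product: 11 (E)-oxacyclopentacos-17-en-2-one, via 17-bromo sulfone 8 (not isolated), via 19-bromo sulfone 9 (not isolated), via trans-episulfone 10 (not isolated)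
Conditions: CBr2F2 (10 equiv), KOH/Al2O3 (excess), t-BuOH/CH2Cl2, 0–5 °C to rt
Reagents that add atoms: none
Why: This is a Ramberg–Bäcklund reaction with in situ halogenation, a reaction type already used to contract macrocyclic sulfones, lactone-bearing ones included. The supported hydroxide removes a proton next to sulfur, the carbanion takes bromine from CBr2F2 to give 8 or 9, and the carbanion then raised on the other flank of sulfur displaces bromide to give episulfone 10. That closure is 3-exo-tet, so the C16–C17 bond forms in a three-membered transition state that needs no dilution, and stereospecific loss of SO2 from 10 turns the 26-membered ring into the 25-membered ring of 11. The CHBr centre and the two episulfone carbons are transient: the strongly basic medium should favour the trans episulfone, in which the two chains avoid each other, and hence E-11, and none of these centres reaches the target. The site of bromination need not be controlled, since 8 and 9 collapse to the same 10. The step does need C–H removal at the sulfone in preference to hydroxide addition to the lactone or its enolisation and bromination, and three things secure this: the sulfone offers four kinetically acidic hydrogens, the large-ring lactone is an unstrained Z-ester no more electrophilic than an open-chain alkyl ester and lies fifteen carbons away, and hydroxide held on Al2O3 in cold t-BuOH/CH2Cl2 without free water acts as a base rather than a nucleophile.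

**Step 5**
Reactants: 11 (E)-oxacyclopentacos-17-en-2-one
Product: 12 oxacyclopentacosan-2-one (24-tetracosanolide)
Conditions: H2 (1 atm), 10% Pd/C, EtOAc, rt
Reagents that add atoms: none
Why: Heterogeneous catalytic hydrogenation of an unhindered 1,2-disubstituted alkene, which converges both alkene geometries on the saturated ring and does not touch an alkyl ester, 11 being freed from sulfur-containing residues by chromatography beforehand so that the catalyst stays active.

**Compound list**
1 | 16-sulfanylhexadecanoic acid (16-mercaptohexadecanoic acid) | OC(=O)CCCCCCCCCCCCCCCS | starting material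
2 | 8-bromooctan-1-ol | OCCCCCCCCBr | starting material
3 | 8-bromooctyl 16-sulfanylhexadecanoate | O=C(CCCCCCCCCCCCCCCS)OCCCCCCCCBr | intermediate
4 | caesium 16-(8-bromooctyloxy)-16-oxohexadecane-1-thiolate (formed in the flask) | [Cs+].[S-]CCCCCCCCCCCCCCCC(=O)OCCCCCCCCBr | intermediate
5 | 1-oxa-18-thiacyclohexacosan-2-one | O=C1CCCCCCCCCCCCCCCSCCCCCCCCO1 | intermediate
6 | 1-oxa-18-thiacyclohexacosan-2-one 18-oxide (racemic at sulfur, formed in the flask) | O=C1CCCCCCCCCCCCCCCS(=O)CCCCCCCCO1 | intermediate
7 | 1-oxa-18-thiacyclohexacosan-2-one 18,18-dioxide | O=C1CCCCCCCCCCCCCCCS(=O)(=O)CCCCCCCCO1 | intermediate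
8 | 17-bromo-1-oxa-18-thiacyclohexacosan-2-one 18,18-dioxide (racemic, formed in the flask) | O=C1CCCCCCCCCCCCCCC(Br)S(=O)(=O)CCCCCCCCO1 | intermediate
9 | 19-bromo-1-oxa-18-thiacyclohexacosan-2-one 18,18-dioxide (racemic, formed in the flask) | O=C1CCCCCCCCCCCCCCCS(=O)(=O)C(Br)CCCCCCCO1 | intermediate
10 | (1R*,25R*)-9-oxa-26-thiabicyclo[23.1.0]hexacosan-10-one 26,26-dioxide (trans episulfone, racemic, one enantiomer drawn, formed in the flask) | O=C1CCCCCCCCCCCCCC[C@@H]2[C@@H](CCCCCCCO1)S2(=O)=O | intermediate
11 | (E)-oxacyclopentacos-17-en-2-one | O=C1CCCCCCCCCCCCCC/C=C/CCCCCCCO1 | intermediate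
12 | oxacyclopentacosan-2-one (24-tetracosanolide) | O=C1CCCCCCCCCCCCCCCCCCCCCCCO1 | target

**Total step count:** 5
**Longest linear sequence:** 5

**Steps most likely to fail**

1. **Step 4.** The contraction may be undercut by hydroxide opening the lactone, by enolisation and bromination at C2, or by a second bromination next to sulfur before the 1,3-elimination sets in. The fallback places the halogen at the sulfide oxidation level, where a chlorosulfonium pathway directs it to the carbons next to sulfur and no base is present.
 - Setting out from 5, NCS (CH2Cl2, 0 °C to rt) should give 17-chloro-1-oxa-18-thiacyclohexacosan-2-one F1 and 19-chloro-1-oxa-18-thiacyclohexacosan-2-one F2.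
 - The crude mixture is oxidised at once with mCPBA (2.2 equiv, CH2Cl2, 0 °C). It passes through 17-chloro-1-oxa-18-thiacyclohexacosan-2-one 18-oxide F3 and 19-chloro-1-oxa-18-thiacyclohexacosan-2-one 18-oxide F4.
 - The oxidation ends at 17-chloro-1-oxa-18-thiacyclohexacosan-2-one 18,18-dioxide F5 and 19-chloro-1-oxa-18-thiacyclohexacosan-2-one 18,18-dioxide F6.
 - Brief treatment of the pair with KOtBu in THF (−40 to 0 °C) then runs the classical Ramberg–Bäcklund reaction through 10 and comes back to the route at 11.
 - No electrophilic halogen and no hydroxide are in the flask during the base treatment, so reversible enolisation of the lactone does no harm.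

2. **Step 2.** Intermolecular S-alkylation (oligomer growth) or oxidative S–S coupling may outrun the ring closure if the stationary thiolate concentration rises or oxygen leaks in. The fallback exchanges the order of the two joining events: the C–S bond is made between two molecules and the ring is closed at the ester.
 - Setting out from 1 and 2, NaOH (2.1 equiv) in degassed EtOH (rt to 50 °C) followed by acidification should give 16-[(8-hydroxyoctyl)sulfanyl]hexadecanoic acid F7.
 - Shiina macrolactonisation follows, with 2-methyl-6-nitrobenzoic anhydride (MNBA) and DMAP in CH2Cl2 at rt and slow addition of the seco acid.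
 - It proceeds through 16-[(8-hydroxyoctyl)sulfanyl]hexadecanoic 2-methyl-6-nitrobenzoic anhydride F8, closes the 26-membered ring and comes back to the route at 5.

3. **Step 1.** S-acylation leading to thioester oligomers, and air oxidation of the thiol at reflux, may erode the chemoselective O-esterification. The fallback masks sulfur and couples under neutral conditions at room temperature.
 - Setting out from 1, trityl chloride in CH2Cl2 (rt) should give 16-(tritylsulfanyl)hexadecanoic acid F9.
 - Steglich esterification with 2 (EDC·HCl, DMAP, CH2Cl2, rt) should give 8-bromooctyl 16-(tritylsulfanyl)hexadecanoate F10.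
 - TFA/Et3SiH in CH2Cl2 (0 °C) removes the trityl group without touching ester or bromide and comes back to the route at 3.

**Further compounds**
F1 | step 4 | 17-chloro-1-oxa-18-thiacyclohexacosan-2-one (racemic) | O=C1CCCCCCCCCCCCCCC(Cl)SCCCCCCCCO1
F2 | step 4 | 19-chloro-1-oxa-18-thiacyclohexacosan-2-one (racemic) | O=C1CCCCCCCCCCCCCCCSC(Cl)CCCCCCCO1
F3 | step 4 | 17-chloro-1-oxa-18-thiacyclohexacosan-2-one 18-oxide (mixture of diastereomers) | O=C1CCCCCCCCCCCCCCC(Cl)S(=O)CCCCCCCCO1
F4 | step 4 | 19-chloro-1-oxa-18-thiacyclohexacosan-2-one 18-oxide (mixture of diastereomers) | O=C1CCCCCCCCCCCCCCCS(=O)C(Cl)CCCCCCCO1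
F5 | step 4 | 17-chloro-1-oxa-18-thiacyclohexacosan-2-one 18,18-dioxide (racemic) | O=C1CCCCCCCCCCCCCCC(Cl)S(=O)(=O)CCCCCCCCO1
F6 | step 4 | 19-chloro-1-oxa-18-thiacyclohexacosan-2-one 18,18-dioxide (racemic) | O=C1CCCCCCCCCCCCCCCS(=O)(=O)C(Cl)CCCCCCCO1
F7 | step 2 | 16-[(8-hydroxyoctyl)sulfanyl]hexadecanoic acid | OC(=O)CCCCCCCCCCCCCCCSCCCCCCCCO
F8 | step 2 | 16-[(8-hydroxyoctyl)sulfanyl]hexadecanoic 2-methyl-6-nitrobenzoic anhydride | OCCCCCCCCSCCCCCCCCCCCCCCCC(=O)OC(=O)c1c(C)cccc1[N+](=O)[O-]
F9 | step 1 | 16-(tritylsulfanyl)hexadecanoic acid | OC(=O)CCCCCCCCCCCCCCCSC(c1ccccc1)(c1ccccc1)c1ccccc1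
F10 | step 1 | 8-bromooctyl 16-(tritylsulfanyl)hexadecanoate | BrCCCCCCCCOC(=O)CCCCCCCCCCCCCCCSC(c1ccccc1)(c1ccccc1)c1ccccc1
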